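# Total synthesis proposal: sideroxylonal C (11)

Chroman numbering (O1, C2, C3, C4, C4a–C8a; ring B primed) is used for all compounds, including the open-chain ones.

## The problem

1. Sideroxylonal C (11) is a chroman: ring A is fused to the O1–C2–C3–C4 pyran. It carries a second, identical diformylphloroglucinol ring (ring B) at C2, isopropyl at C3 and isobutyl at C4.
2. The SMILES reads as 2R,3R,4R. H2/H3 and H3/H4 are both anti, so the array is 2,3-trans and 3,4-trans.
3. The three stereocentres are contiguous and have no polar handle or other stereogenic element nearby. C3 and C4 must therefore be set by an external chiral agent, while C2 can be controlled from C3.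
4. The C2–O1 bond is the weak point. It is a benzylic ether between an acidic phenol (ring A) and a trihydroxyphenyl-substituted carbon. It can open to an o-quinone methide, which threatens C2 (and C3, through the styrene tautomer) but also offers a way to form C2.
5. Four formyl groups and five free phenols rule out hydrides, organometallics, hydrogenation, primary amines and strong base late in the route. Protecting ten oxygens would cost more steps than the skeleton.
6. The feature that the key step exploits is this. C2 bears O1 and C1′ and is at the aldehyde oxidation level, and C2–C3 with the isopropyl group is an intact isovaleraldehyde. C4 with its isobutyl group is the carbonyl carbon of a second isovaleraldehyde. C4a (ring A) and C1′ (ring B) are each the only unsubstituted carbon of one and the same nucleophile, 2,4-diformylphloroglucinol 3.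
7. Ring A in its open form is symmetric about the C4a–C7 axis, so either ortho oxygen can become O1 and no regiochemical question arises.

## Retrosynthesis

**11 ⇒ 8 + 3.**
- Bonds cut: C2–C1′. O1–C2 is opened and re-formed on the way, via hydroxy aldehyde 9 and o-quinone methide 10.
- Why this cut: C2 is a masked aldehyde, and ring B is the arene 3, which condenses with aldehydes at its one free carbon.
- Against the neighbours: cutting O1–C2 alone leaves the whole carbon skeleton to be made. Cutting C2–C3 would need a C3 carbanion without any activating group.
- Simplification: 26 carbons become 18, one arene and one stereocentre fall away, and the piece removed is a compound the route needs anyway.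
- Asked of the forward reaction: condensation of a hindered, lactol-masked aldehyde with 3, closure of 10 with 2,3-trans selectivity, and no enolisation at C3.

**8 ⇒ 3 + 4 + 4 (via 5, 6, 7).**
- Bonds cut: C4–C4a, C3–C4 and O1–C2.
- Why this cut: lactol 8 is 3 plus two molecules of isovaleraldehyde 4 minus water. One molecule of 4 is used as an electrophile and gives o-quinone methide 5. The other is used as a nucleophile, as its enamine 6 with a chiral secondary amine.
- Against the neighbours: the C3–C4 bond is formed where asymmetric induction is reliable, at the α-carbon of an aldehyde enamine, and not at a weakly nucleophilic styrene. The formyl groups serve as blocking and activating groups. They leave 3 one reactive carbon, make it as acidic as a cyclic 1,3-dicarbonyl compound, and make 5 a true Michael acceptor.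
- Simplification: a C18 bicycle with two defined stereocentres goes back to a C8 and a C5 compound.
- Asked of the forward reaction: face control at C3, syn topicity for C4, and interception of 5 by 6 ahead of all other nucleophiles.

**3 ⇒ 1.**
- Bonds cut: the two aryl–CHO bonds.
- Forward reaction: twofold electrophilic formylation of phloroglucinol 1 via bis(iminium) salt 2. It must stop after the second formyl group.

## Roads not taken

**Alternative 1:** the most obvious cut, C3–C4 and O1–C2 at once.
- Forward key step: hetero-Diels–Alder reaction of o-quinone methide 5 with its own tautomer, (E)-2,4,6-trihydroxy-5-(3-methylbut-1-enyl)benzene-1,3-dicarbaldehyde A1. This is dimerisation of one C13 unit, made asymmetric by a chiral Brønsted acid.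
- Weakness 1: both partners come from one precursor and interconvert by proton shift, so their ratio and geometry cannot be set.
- Weakness 2: A1 is a weak nucleophile, so heat or strong acid is needed. Under these conditions the uncatalysed reaction, E/Z isomerisation and endo/exo competition open paths to several of the four diastereomers.
- Weakness 3: a chiral acid would have to order two nearly identical polyphenols with five hydrogen-bonding oxygens each. The known asymmetric cycloadditions of this type rely on aryl-substituted methides, which cannot tautomerise.
- Why the chosen plan is better: it splits the same formal dimerisation into two Michael events, and the first of them is under covalent catalyst control.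

**Alternative 2:** cut C4–C4a and keep C3–C4.
- Forward key step: (E)-2-isopropyl-5-methylhex-2-enal A2, the commercial aldol dimer of 4, would take up 3 by conjugate addition under iminium catalysis and give 8 after protonation at C3.
- Weakness 1: an α-isopropyl enal forms iminium ions poorly with secondary amines because of allylic strain. The primary amines that tolerate α-branching would be trapped by the formyl groups of 3 as vinylogous amides.
- Weakness 2: without iminium activation, 3 adds 1,2 and electrocyclises to 5,7-dihydroxy-2-isobutyl-3-isopropyl-2H-chromene-6,8-dicarbaldehyde A3, with oxygen on the wrong carbon.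
- Weakness 3: C3 would arise from an uncontrolled protonation.
- Why the chosen plan is better: it reaches the same lactol from simpler compounds with both centres set in the bond-forming event.

**Alternative 3:** cut no skeletal bond, only the three C–H bonds at the stereocentres.
- Forward key step: condensation of 1 with 1-(2,4,6-trihydroxyphenyl)-2-isopropyl-5-methylhexane-1,3-dione A4 gives the flat flavylium salt A5. Asymmetric reduction and fourfold formylation follow.
- Weakness 1: hydrogenation adds syn across C3=C4. A hydride/proton/hydride sequence protonates C3 anti to the C4 substituent. Both lead to 3,4-cis, so the all-trans array is out of reach.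
- Weakness 2: A5 is severely crowded, A4 needs protected phenols, and the formyl groups must be added last to an acid-labile 2-(trihydroxyphenyl)chroman.
- Why the chosen plan is better: the key step of this alternative makes no carbon–carbon bond, so its precursor is no simpler than the product.

Key step: step 2

Assumption: the C2 configuration of 7 and 8 is left open in name and SMILES, since both epimers pass through the same trigonal C2 in step 3.

## Route

Step 1
Reactants: 1 phloroglucinol
Product: 3 2,4-diformylphloroglucinol (2,4,6-trihydroxybenzene-1,3-dicarbaldehyde), via bis(iminium) salt 2 (not isolated)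
Conditions: POCl3 (2.1 equiv), DMF (2.1 equiv), 1,4-dioxane, 0 °C to rt; then ice-water
Reagents that add atoms: N,N-dimethylformamide CN(C)C=O; water O
Why: Vilsmeier–Haack formylation; 1 is reactive enough to take up two iminium groups at room temperature, and these deactivate the ring so that the third position should stay free when two equivalents of reagent are used. Hydrolysis of 2 on work-up gives 3.

Step 2
Reactants: 3 2,4-diformylphloroglucinol; 4 isovaleraldehyde (3-methylbutanal, two molecules are built in)
Product: 8 lactol (3R,4R)-2,5,7-trihydroxy-4-isobutyl-3-isopropylchromane-6,8-dicarbaldehyde (both C2 epimers), via o-quinone methide 5 (not isolated), via enamine 6 (not isolated), via aminal 7 (not isolated)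
Conditions: (S)-α,α-diphenylprolinol trimethylsilyl ether (20 mol%), 4 (4 equiv), MeCN, 0 °C, 3 in THF added over 6 h; aq. citric acid work-up
Reagents that add atoms: none
Why: Mechanism: the secondary amine condenses 4 with the one free ring carbon of 3 (Mannich addition, then loss of the amine, i.e. a Knoevenagel-type condensation) to o-quinone methide 5 and at the same time converts a second molecule of 4 into E-enamine 6. The β-carbon of 6 adds to the methide carbon of 5 (C3–C4), the phenoxide oxygen closes on the iminium carbon (O1–C2) to aminal 7, and the water set free in the condensation hydrolyses 7 to lactol 8 and returns the amine. The closest known reaction types are the amine-catalysed three-component Knoevenagel/Michael union of an aldehyde, an enolisable carbonyl compound and a cyclic 1,3-dicarbonyl acid, and the diarylprolinol-ether-catalysed formal [4+2] addition of aliphatic aldehydes to o-quinone methides generated in situ. The pyran ring closes either in concert with C3–C4 (inverse-demand hetero-Diels–Alder, [4+2]) or stepwise as a 6-exo-trig attack of O1 on C2=N+, and both give the same product. C3 is set by the catalyst: the CPh2OTMS group of the (S)-amine covers one face of the s-trans E-enamine, so that 5 is bound on the open face, the same sense as in additions of 4 to nitroalkenes, which corresponds to 3R. C4 is set relative to C3 by the compact endo (synclinal) approach, with the methide oxygen under the enamine nitrogen and the isobutyl group on the outside of the heterodiene; this syn topicity means 3,4-trans in the ring and hence 4R, while C2 is formed as a mixture that is of no consequence because C2 becomes trigonal again in step 3. The step needs chemoselectivity for 6 over the other partners of 5 (the anion of 3 and the styrene tautomer A1), which is secured by adding 3 slowly to an excess of 4 so that little 3 and 5 are ever present beside the far more nucleophilic enamine. The formyl groups of 3 are vinylogous acids locked in hydrogen bonds and the product aldehyde is α-branched and masked as lactol, so neither should engage the hindered amine.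

Step 3
Reactants: 8 lactol; 3 2,4-diformylphloroglucinol
Product: 11 sideroxylonal C, via hydroxy aldehyde 9 (not isolated), via o-quinone methide 10 (not isolated)
Conditions: 3 (1.05 equiv), NaOAc (0.3 equiv), AcOH, 35–40 °C; poured into cold 0.1 M HCl at full conversion
Reagents that add atoms: none
Why: Knoevenagel-type condensation of 3 with an aldehyde to an o-quinone methide, then intramolecular oxa-Michael addition (6-exo-trig): 8 opens readily to 9 because O1 belongs to an acidic, electron-poor phenol (which also disfavours a cyclic oxocarbenium ion and thus loss of H3), the free carbon of 3 adds to the formyl group, loss of water gives 10, and either of the two equivalent ortho hydroxyl groups of ring A closes the ring. C2 is set by C3: allylic 1,3-strain with the two oxygens that flank C1′ keeps H3 in the methide plane, so O1, tethered through C4, attacks the face opposite to isopropyl in an all-equatorial chair and H2 ends anti to H3 (2,3-trans, 2R). The weakly acidic buffer, the low temperature and the acidic quench are chosen so that C3 is not enolised and the closure is not reversed.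

## Compound list

1 | phloroglucinol (benzene-1,3,5-triol) | Oc1cc(O)cc(O)c1 | starting material
2 | 2,4-bis(dimethyliminiomethyl)phloroglucinol, drawn as the dichloride | C[N+](C)=Cc1c(O)cc(O)c(C=[N+](C)C)c1O.[Cl-].[Cl-] | intermediate
3 | 2,4-diformylphloroglucinol (2,4,6-trihydroxybenzene-1,3-dicarbaldehyde) | O=Cc1c(O)cc(O)c(C=O)c1O | intermediate
4 | isovaleraldehyde (3-methylbutanal) | CC(C)CC=O | starting material
5 | o-quinone methide of ring A: 2,4-dihydroxy-5-(3-methylbutylidene)-6-oxocyclohexa-1,3-diene-1,3-dicarbaldehyde | CC(C)CC=C1C(=O)C(C=O)=C(O)C(C=O)=C1O | intermediate
6 | (E)-enamine of 4 with (S)-α,α-diphenylprolinol trimethylsilyl ether | CC(C)/C=C/N1CCC[C@H]1C(c1ccccc1)(c1ccccc1)O[Si](C)(C)C | intermediate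
7 | (3R,4R)-2-amino chroman (N,O-aminal of 8 with the catalyst, C2 open) | CC(C)C[C@H]1c2c(O)c(C=O)c(O)c(C=O)c2OC(N2CCC[C@H]2C(c2ccccc2)(c2ccccc2)O[Si](C)(C)C)[C@@H]1C(C)C | intermediate
8 | (3R,4R)-2,5,7-trihydroxy-4-isobutyl-3-isopropylchromane-6,8-dicarbaldehyde (both C2 epimers) | CC(C)C[C@H]1c2c(O)c(C=O)c(O)c(C=O)c2OC(O)[C@@H]1C(C)C | intermediate
9 | (2R,3R)-3-(3,5-diformyl-2,4,6-trihydroxyphenyl)-2-isopropyl-5-methylhexanal (open form of 8) | CC(C)C[C@@H](c1c(O)c(C=O)c(O)c(C=O)c1O)[C@@H](C(C)C)C=O | intermediate
10 | o-quinone methide of ring B: open-chain isomer of 11 with C2=C1′, C3 and C4 configured as in 9 | CC(C)C[C@@H](c1c(O)c(C=O)c(O)c(C=O)c1O)[C@@H](C(C)C)C=C1C(=O)C(C=O)=C(O)C(C=O)=C1O | intermediate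
11 | sideroxylonal C, (2R,3R,4R)-2-(3,5-diformyl-2,4,6-trihydroxyphenyl)-5,7-dihydroxy-4-isobutyl-3-isopropylchromane-6,8-dicarbaldehyde | CC(C)C[C@H]1c2c(O)c(C=O)c(O)c(C=O)c2O[C@@H](c2c(O)c(C=O)c(O)c(C=O)c2O)[C@@H]1C(C)C | target

## Step count and risks

Total step count: 3. Longest linear sequence: 3 (1 → 3 → 8 → 11). Compound 3 enters twice.

**Step 2 (key step).**
- Most likely failure: interception of 5 by partners other than 6. These are C-attack by the anion of 3, or proton shift followed by self-cycloaddition. The cause is that 5 is formed in a medium that still holds its own precursor.
- Second risk: loss of catalyst activity, through protonation by the acidic phenol and reversible binding to the formyl groups.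
- Third risk: incomplete syn topicity, or reversal of the Michael addition through the product enamine. Incomplete topicity gives a diastereomer and not the enantiomer, so it can be removed at the stage of 8.
- Fallback (from 3, back at 8): the generation of 5 is uncoupled from the amine. Compounds 3 and 4 are condensed with p-toluenesulfinic acid under acid (three-component sulfonylalkylation of a phenol) to the storable sulfone 2,4,6-trihydroxy-5-[3-methyl-1-(4-methylphenylsulfonyl)butyl]benzene-1,3-dicarbaldehyde F1. F1 is then treated with 4, the same amine and solid NaHCO3. Compound 5 is released slowly by loss of sulfinate in a medium free of 3 and is taken up by 6 to give 8. 2-(1-Sulfonylalkyl)phenols are established o-quinone methide precursors in asymmetric organocatalysis.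

**Step 3.**
- Most likely failure: slow carbon–carbon bond formation at the doubly branched, lactol-masked aldehyde, which leaves time for enolisation at C3.
- Second risk: re-opening of C2–O1 under the reaction conditions. C2 would then drift from the kinetic 2,3-trans closure toward an equilibrium mixture. The all-trans isomer has its isobutyl group equatorial next to 5-OH and need not be the most stable one.
- Fallback (from 8, back at 11): ring B is brought in as the far more nucleophilic parent phenol and formylated afterwards. Lactol 8 is condensed with an excess of 1 under mild acid at or below room temperature. This gives (2R,3R,4R)-5,7-dihydroxy-4-isobutyl-3-isopropyl-2-(2,4,6-trihydroxyphenyl)chromane-6,8-dicarbaldehyde F2, by the same closure with the same control of C2 by C3. The two free positions of ring B are then formylated under the Vilsmeier–Haack conditions of step 1 to give 11. Ring A has no free position, so no regiochemical issue arises.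

**Step 1.**
- Most likely failure: statistical formylation (too little or too much), followed by a difficult separation of very polar polyphenol aldehydes.
- Fallback (from 1, back at 3): O-methylation of 1 (Me2SO4, K2CO3, acetone) gives 1,3,5-trimethoxybenzene F3. Twofold Rieche formylation (Cl2CHOMe, TiCl4, CH2Cl2) gives the non-polar, easily purified 2,4,6-trimethoxybenzene-1,3-dicarbaldehyde F4. BBr3 then cleaves the three ethers, each of which lies ortho to a formyl group, to give 3.

## Further compounds

F1 | step 2 | 2,4,6-trihydroxy-5-[3-methyl-1-(4-methylphenylsulfonyl)butyl]benzene-1,3-dicarbaldehyde (racemic) | CC(C)CC(c1c(O)c(C=O)c(O)c(C=O)c1O)S(=O)(=O)c1ccc(C)cc1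
F2 | step 3 | (2R,3R,4R)-5,7-dihydroxy-4-isobutyl-3-isopropyl-2-(2,4,6-trihydroxyphenyl)chromane-6,8-dicarbaldehyde | CC(C)C[C@H]1c2c(O)c(C=O)c(O)c(C=O)c2O[C@@H](c2c(O)cc(O)cc2O)[C@@H]1C(C)C
F3 | step 1 | 1,3,5-trimethoxybenzene | COc1cc(OC)cc(OC)c1
F4 | step 1 | 2,4,6-trimethoxybenzene-1,3-dicarbaldehyde | COc1cc(OC)c(C=O)c(OC)c1C=O
A1 | alternative 1 | (E)-2,4,6-trihydroxy-5-(3-methylbut-1-enyl)benzene-1,3-dicarbaldehyde | CC(C)/C=C/c1c(O)c(C=O)c(O)c(C=O)c1O
A2 | alternative 2 | (E)-2-isopropyl-5-methylhex-2-enal | CC(C)C/C=C(\C(C)C)C=O
A3 | alternative 2 | 5,7-dihydroxy-2-isobutyl-3-isopropyl-2H-chromene-6,8-dicarbaldehyde (racemic) | CC(C)CC1Oc2c(C=O)c(O)c(C=O)c(O)c2C=C1C(C)C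
A4 | alternative 3 | 1-(2,4,6-trihydroxyphenyl)-2-isopropyl-5-methylhexane-1,3-dione (racemic) | CC(C)CC(=O)C(C(C)C)C(=O)c1c(O)cc(O)cc1O
A5 | alternative 3 | 5,7-dihydroxy-4-isobutyl-3-isopropyl-2-(2,4,6-trihydroxyphenyl)chromenylium chloride | CC(C)Cc1c(C(C)C)c(-c2c(O)cc(O)cc2O)[o+]c2cc(O)cc(O)c12.[Cl-]
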